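**Plan**
- Retrosynthesis: the C2–Br and C3–Br bonds are cut first (C2–Br back to a C2 carboxyl group, C3–Br back to C3–H), then N1–C7a and C3–C3a of the five-membered ring are cut together.
- Enabling feature: N1 and C3 sit on the adjacent benzene carbons C7a and C3a, and the C4 bromine flanks C3a. This is the pattern left by a 3-bromoaryne that takes a nucleophile at its distal carbon and an electrophile at the carbon beside bromine.
- Forward: the benzene ring is bought as 2,4,6-tribromophenol and converted into an ortho-silylaryl triflate. The derived 3,5-dibromobenzyne is then annulated with N-Boc dehydroalanine methyl ester, closing the pyrroline ring in one step.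
- Finish: Boc removal, dehydrogenation to the indole, saponification, then NBS bromination at C3 with ipso-bromodecarboxylation at C2.
- Stereochemistry: the target is achiral; the indoline C2 centre is formed racemic and disappears on aromatisation.

Key step: step 3

Remark on the chemistry: indole numbering is used throughout, and compounds 8 and 9 are carried as racemates because their only stereocentre is destroyed in step 5.

**Step 1**
Reactants: 1 2,4,6-tribromophenol
Product: 2 (2,4,6-tribromophenoxy)trimethylsilane
Conditions: HMDS (neat), 80 °C; excess reagent removed in vacuo, crude product used directly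
Reagents that add atoms: hexamethyldisilazane, C[Si](C)(C)N[Si](C)(C)C
Why: O-silylation of an acidic phenol by HMDS with loss of ammonia is a standard, clean protection that needs no chromatography.

**Step 2**
Reactants: 2 (2,4,6-tribromophenoxy)trimethylsilane
Product: 5 2,4-dibromo-6-(trimethylsilyl)phenyl trifluoromethanesulfonate, via ortho-lithiated silyl ether 3 (not isolated), via lithium silylphenoxide 4 (not isolated)
Conditions: n-BuLi (1.05 equiv), THF, −100 → −80 °C; then Tf2O (1.2 equiv), −100 → −80 °C; cold aq. NaHCO3
Reagents that add atoms: n-butyllithium, [Li]CCCC (lithium of 3 and 4 only); trifluoromethanesulfonic anhydride, O=S(=O)(OS(=O)(=O)C(F)(F)F)C(F)(F)F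
Why: Bromine–lithium exchange should occur at one of the two equivalent bromines ortho to the silyloxy group, the ortho-lithio species is drained irreversibly by anionic 1,3 O→C silyl migration (retro-Brook rearrangement), and the phenoxide is O-triflated in the same flask, the standard route from ortho-bromophenols to ortho-silylaryl triflates.

**Step 3**
Reactants: 5 2,4-dibromo-6-(trimethylsilyl)phenyl trifluoromethanesulfonate (1.5 equiv); 6 methyl 2-[(tert-butoxycarbonyl)amino]acrylate
Product: 8 1-tert-butyl 2-methyl 4,6-dibromoindoline-1,2-dicarboxylate (racemic), via 3,5-dibromobenzyne 7 (not isolated)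
Conditions: Bu4N[Ph3SiF2] (2 equiv), THF, 23 °C
Reagents that add atoms: none
Why: Fluoride attacks the silicon of 5 and triflate departs to give aryne 7; the carbamate nitrogen of 6 adds to the aryne carbon remote from bromine (N1–C7a), and the aryl anion formed beside bromine adds to the acrylate terminus (C3–C3a) before the resulting ester enolate is protonated. The closest known reaction is the fluoride-induced annulation of arynes with N-carbamoyl dehydroamino esters to indoline-2-carboxylates, combined with the established distal attack of nucleophiles on 3-haloarynes. The five-membered ring closes by a 5-endo-trig conjugate addition, feasible here because the nucleophile is an in-plane sp2 aryl anion held directly next to the enamide acceptor. The one new stereocentre, C2, comes from unbiased protonation of the enolate, so 8 is racemic, which does not matter because C2 becomes sp2 in step 5. The step needs regioselective nitrogen addition to an unsymmetrical aryne, and the inductively withdrawing bromine next to the triple bond secures it by making the distal aryne carbon the more electrophilic one and by stabilising the negative charge that develops at the proximal carbon. Ring closure must also outrun protonation or bromide loss from the ortho-bromoaryl anion, which the tethered acceptor and the non-coordinating ammonium counter-ion should favour.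

**Step 4**
Reactants: 8 1-tert-butyl 2-methyl 4,6-dibromoindoline-1,2-dicarboxylate (racemic)
Product: 9 methyl 4,6-dibromoindoline-2-carboxylate (racemic)
Conditions: TFA, CH2Cl2, 0 °C → rt; aq. NaHCO3 work-up
Reagents that add atoms: none
Why: Acidolytic Boc cleavage leaves the methyl ester and aryl bromides untouched and frees the aniline-type nitrogen, which makes the following dehydrogenation easy.

**Step 5**
Reactants: 9 methyl 4,6-dibromoindoline-2-carboxylate (racemic)
Product: 10 methyl 4,6-dibromo-1H-indole-2-carboxylate
Conditions: DDQ (1.1 equiv), toluene, rt
Reagents that add atoms: none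
Why: DDQ dehydrogenation of an N-unsubstituted indoline proceeds by nitrogen-assisted hydride abstraction at C2 and loss of the C3 proton, driven by aromatisation, and it removes the racemic centre.

**Step 6**
Reactants: 10 methyl 4,6-dibromo-1H-indole-2-carboxylate
Product: 11 4,6-dibromo-1H-indole-2-carboxylic acid
Conditions: LiOH·H2O, THF/MeOH/H2O, 50 °C; then 1 M HCl
Reagents that add atoms: lithium hydroxide, [Li+].[OH-]
Why: Saponification of the methyl ester by acyl–oxygen cleavage gives the carboxylate, released on acidification, while the indole N–H and the aryl bromides are inert to hydroxide.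

**Step 7**
Reactants: 11 4,6-dibromo-1H-indole-2-carboxylic acid
Product: 13 2,3,4,6-tetrabromo-1H-indole, via 3,4,6-tribromo-1H-indole-2-carboxylic acid 12 (not isolated)
Conditions: NBS (2.1 equiv), DMF, 0 °C → rt, dark
Reagents that add atoms: N-bromosuccinimide, O=C1CCC(=O)N1Br
Why: The first equivalent of NBS brominates C3, the most nucleophilic position, by electrophilic aromatic substitution, and the second attacks C2 ipso so that the σ-complex loses CO2 instead of a proton, a halodecarboxylation known for indole-2-carboxylic acids and other electron-rich heteroarene acids.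

**Compound list**
1 | 2,4,6-tribromophenol | Oc1c(Br)cc(Br)cc1Br | starting material
2 | (2,4,6-tribromophenoxy)trimethylsilane | C[Si](C)(C)Oc1c(Br)cc(Br)cc1Br | intermediate
3 | [3,5-dibromo-2-(trimethylsilyloxy)phenyl]lithium | [Li]c1cc(Br)cc(Br)c1O[Si](C)(C)C | intermediate
4 | lithium 2,4-dibromo-6-(trimethylsilyl)phenoxide | [Li+].[O-]c1c(Br)cc(Br)cc1[Si](C)(C)C | intermediate
5 | 2,4-dibromo-6-(trimethylsilyl)phenyl trifluoromethanesulfonate | C[Si](C)(C)c1cc(Br)cc(Br)c1OS(=O)(=O)C(F)(F)F | intermediate
6 | methyl 2-[(tert-butoxycarbonyl)amino]acrylate | C=C(NC(=O)OC(C)(C)C)C(=O)OC | starting material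
7 | 3,5-dibromobenzyne (3,5-dibromo-1,2-didehydrobenzene) | BrC1=CC(Br)=CC#C1 | intermediate
8 | 1-tert-butyl 2-methyl 4,6-dibromoindoline-1,2-dicarboxylate (racemic) | COC(=O)C1Cc2c(Br)cc(Br)cc2N1C(=O)OC(C)(C)C | intermediate
9 | methyl 4,6-dibromoindoline-2-carboxylate (racemic) | COC(=O)C1Cc2c(Br)cc(Br)cc2N1 | intermediate
10 | methyl 4,6-dibromo-1H-indole-2-carboxylate | COC(=O)c1cc2c(Br)cc(Br)cc2[nH]1 | intermediate
11 | 4,6-dibromo-1H-indole-2-carboxylic acid | OC(=O)c1cc2c(Br)cc(Br)cc2[nH]1 | intermediate
12 | 3,4,6-tribromo-1H-indole-2-carboxylic acid | OC(=O)c1[nH]c2cc(Br)cc(Br)c2c1Br | intermediate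
13 | 2,3,4,6-tetrabromo-1H-indole | Brc1cc(Br)c2c(Br)c(Br)[nH]c2c1 | target

**Step count**
Total steps: 7. Longest linear sequence: 7 steps (1 → 13); compound 6 is purchased.

**Steps most likely to fail**

Step 3. The ortho-bromoaryl anion may be protonated, or may expel bromide, faster than it closes the 5-endo ring, so that only N-arylation takes place. The fallback sets out from 5 and comes back at 11, and asks the aryne for N-arylation only. Methyl pyruvate is condensed with tosylhydrazide to methyl 2-(2-tosylhydrazinylidene)propanoate F1. Compound 5, F1 and CsF in MeCN should give methyl 2-[2-(3,5-dibromophenyl)-2-tosylhydrazinylidene]propanoate F2, with nitrogen again at the distal aryne carbon and a proton beside bromine. BF3·OEt2 in hot MeCN then triggers Fischer indolisation; the sigmatropic shift can only reach one of two equivalent ortho carbons, each flanked by bromine, so it should give methyl 4,6-dibromo-1-tosyl-1H-indole-2-carboxylate F3. KOH in aqueous MeOH at reflux removes both the sulfonyl group and the ester to give 11.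

Step 7. The second bromination may go to C7 or C5, re-attack C3, or stall at 12 instead of displacing the carboxyl group. The fallback sets out from 11 and comes back at 13, separating decarboxylation from bromination. Protodecarboxylation with Ag2CO3 (catalytic) and AcOH in DMSO at 120 °C should give 4,6-dibromo-1H-indole F4. Stepwise NBS bromination in DMF then brominates C3 first to give 3,4,6-tribromo-1H-indole F5, and C2 second to give 13.

Step 2. O-triflation of the crowded lithium phenoxide may lag behind desilylation or decomposition on warming, or the triflate may be lost on purification. The fallback sets out from 2 and comes back at 8, dispensing with the isolated triflate. After exchange and silyl migration the phenoxide is quenched with aqueous NH4Cl to give 2,4-dibromo-6-(trimethylsilyl)phenol F6. This phenol, 6, nonafluorobutanesulfonyl fluoride and Cs2CO3 with 18-crown-6 in MeCN should form 2,4-dibromo-6-(trimethylsilyl)phenyl nonafluorobutane-1-sulfonate F7 in the flask. The fluoride released in its formation desilylates it to aryne 7, which is trapped by 6 to give 8.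

**Further compounds**
F1 | step 3 | methyl 2-(2-tosylhydrazinylidene)propanoate | COC(=O)C(C)=NNS(=O)(=O)c1ccc(C)cc1
F2 | step 3 | methyl 2-[2-(3,5-dibromophenyl)-2-tosylhydrazinylidene]propanoate | COC(=O)C(C)=NN(c1cc(Br)cc(Br)c1)S(=O)(=O)c1ccc(C)cc1
F3 | step 3 | methyl 4,6-dibromo-1-tosyl-1H-indole-2-carboxylate | COC(=O)c1cc2c(Br)cc(Br)cc2n1S(=O)(=O)c1ccc(C)cc1
F4 | step 7 | 4,6-dibromo-1H-indole | Brc1cc(Br)c2cc[nH]c2c1
F5 | step 7 | 3,4,6-tribromo-1H-indole | Brc1cc(Br)c2c(Br)c[nH]c2c1
F6 | step 2 | 2,4-dibromo-6-(trimethylsilyl)phenol | C[Si](C)(C)c1cc(Br)cc(Br)c1O
F7 | step 2 | 2,4-dibromo-6-(trimethylsilyl)phenyl nonafluorobutane-1-sulfonate | C[Si](C)(C)c1cc(Br)cc(Br)c1OS(=O)(=O)C(F)(F)C(F)(F)C(F)(F)C(F)(F)F
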